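**Retrosynthetic overview**

The target 16 is 3,6-dibromo-2-(2,4-dibromophenoxy)phenol. In ring A the two oxygen-bearing carbons C1 (OH) and C2 (OAr) are adjacent, and each has a C–Br bond on its outer side (C6–Br and C3–Br), so C1/C2 are read as the two carbons of the symmetric 3,6-dibromobenzyne.
Disconnections: C1–OH back to C1–B (boronic acid 15, oxidation); then O–C2 and C1–B together back to the aryne, 2,4-dibromophenoxide (ring B) and B(OMe)3.
The aryne comes from 3,6-dibromo-2-iodophenyl 4-chlorobenzenesulfonate 7 by iodine–magnesium exchange. Compound 7 comes from 2,5-dibromophenol by carbamate-directed ortho-lithiation/iodination, carbamate hydrolysis and sulfonylation.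
No ring is formed in the route; rings A and B are both bought as dibromophenols.

Key step: step 5

Remark: the target is achiral, so no stereocentre has to be set. Ring A is numbered as in the target (C1 OH, C2 OAr, C3 and C6 Br).

Step 1
Reactants: 1 2,5-dibromophenol
Product: 2 2,5-dibromophenyl N,N-diethylcarbamate
Conditions: ClC(O)NEt2, K2CO3, MeCN, reflux
Reagents that add atoms: N,N-diethylcarbamoyl chloride, CCN(CC)C(Cl)=O
Why: O-Carbamoylation of the phenoxide with a carbamoyl chloride is a routine acylation and installs the group that will direct the ortho-metalation.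

Step 2
Reactants: 2 2,5-dibromophenyl N,N-diethylcarbamate
Product: 4 3,6-dibromo-2-iodophenyl N,N-diethylcarbamate, via 3,6-dibromo-2-lithiophenyl N,N-diethylcarbamate 3 (not isolated)
Conditions: LiN(iPr)2 (1.1 equiv), THF, −78 °C, 30 min; then I2 in THF, −78 °C → rt; aq Na2S2O3
Reagents that add atoms: iodine, II
Why: Directed ortho-metalation: the only hydrogen ortho to the carbamate lies between the carbamate oxygen and a bromine and is the most acidic site, the amide base at −78 °C should remove it without bromine–lithium exchange, carbamoyl migration or LiBr loss, and iodine then quenches the aryllithium.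

Step 3
Reactants: 4 3,6-dibromo-2-iodophenyl N,N-diethylcarbamate
Product: 5 3,6-dibromo-2-iodophenol
Conditions: KOH (excess), EtOH/H2O, reflux; then aq HCl
Reagents that add atoms: none
Why: Alkaline hydrolysis of an O-aryl carbamate by hydroxide attack at the carbonyl, helped by the good leaving-group ability of the trihalophenoxide; the unactivated aryl halides should not be substituted under these conditions.

Step 4
Reactants: 5 3,6-dibromo-2-iodophenol; 6 4-chlorobenzenesulfonyl chloride
Product: 7 3,6-dibromo-2-iodophenyl 4-chlorobenzenesulfonate
Conditions: Et3N, DMAP (cat.), CH2Cl2, 0 °C → rt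
Reagents that add atoms: 4-chlorobenzenesulfonyl chloride (compound 6), O=S(=O)(Cl)c1ccc(Cl)cc1
Why: Sulfonylation of an acidic phenol with a sulfonyl chloride under amine base and DMAP catalysis; the phenoxide forms easily and should attack sulfur despite the two ortho halogens.

Step 5
Reactants: 7 3,6-dibromo-2-iodophenyl 4-chlorobenzenesulfonate; 8 2,4-dibromophenol; 9 trimethyl borate
Product: 15 [3,6-dibromo-2-(2,4-dibromophenoxy)phenyl]boronic acid, via chloromagnesium 2,4-dibromophenoxide 10 (not isolated), via magnesiated aryl sulfonate 11 (not isolated), via 3,6-dibromobenzyne 12 (not isolated), via adduct arylmagnesium chloride 13 (not isolated), via dimethyl boronate ester 14 (not isolated)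
Conditions: flask A: 8 (2.0 equiv), iPrMgCl·LiCl (2.0 equiv, titrated), THF, −20 °C; flask B: 7, iPrMgCl (1.05 equiv), THF, −78 °C, 20 min; A into B at −78 °C, then −78 → −10 °C (slow, dilute); recool to −78 °C, B(OMe)3 (4 equiv), → rt; aq NH4Cl/1 M HCl; crude 15 carried on
Reagents that add atoms: 2,4-dibromophenol (compound 8), Oc1ccc(Br)cc1Br; trimethyl borate (compound 9), COB(OC)OC; water, O
Why: Proposed new method: iPrMgCl exchanges only the C–I bond of 7 at −78 °C (iodine–magnesium exchange is far faster than bromine–magnesium exchange), and on warming the arylmagnesium 11 expels magnesium 4-chlorobenzenesulfonate to give 3,6-dibromobenzyne 12, whose strained bond takes up the oxygen of phenoxide 10 in the ring plane (new O–C2 bond) and leaves the carbanion at C1 as arylmagnesium 13, which is then borylated by B(OMe)3 (new C1–B bond) and hydrolysed to 15. The closest known reaction type is aryne generation from 2-magnesiated aryl sulfonates with addition of magnesium thiolates or amides and electrophilic capture of the resulting arylmagnesium, together with the O-arylation of phenols by arynes; the pairing of an oxygen nucleophile with a boron electrophile on such an aryne is the untested part. No ring is closed and no stereocentre is formed, so neither a mode of closure nor a controlling element is needed. Regiochemistry takes care of itself because 12 is symmetric, with a bromine next to each aryne carbon, so attack at either carbon gives the same adduct, and the two bromines both raise the electrophilicity of 12 and stabilise the carbanion of 13. The selectivities that must be secured are loss of sulfonate and not of MgBrCl from 11 (the sulfonate is the far better, magnesium-coordinated leaving group below 0 °C), O-attack of 10 in preference to attack by 11 or 13 on 12 (excess 10, LiCl, slow warming, dilution), and survival of the ortho-bromo arylmagnesium 13 until capture (temperature kept at or below −10 °C). B(OMe)3 is added only after the aryne has been consumed, because borate present earlier would capture 11 before sulfonate loss and would exchange methoxide with the phenoxide.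

Step 6
Reactants: 15 [3,6-dibromo-2-(2,4-dibromophenoxy)phenyl]boronic acid
Product: 16 3,6-dibromo-2-(2,4-dibromophenoxy)phenol
Conditions: 30% aq H2O2, THF, NaH2PO4/Na2HPO4 buffer (pH 8), 0 °C → rt; aq Na2S2O3; chromatography (recovers excess 8)
Reagents that add atoms: hydrogen peroxide, OO
Why: Oxidation of an arylboronic acid by hydroperoxide (addition to boron, 1,2-aryl shift from boron to oxygen, hydrolysis of the borate ester) should replace C1–B by C1–OH at the same carbon, the near-neutral buffer at low temperature keeping protodeboronation of the di-ortho-substituted boronic acid slow while aryl bromides and the diaryl ether stay untouched.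

**Compound list**

1 | 2,5-dibromophenol | Oc1cc(Br)ccc1Br | starting material
2 | 2,5-dibromophenyl N,N-diethylcarbamate | CCN(CC)C(=O)Oc1cc(Br)ccc1Br | intermediate
3 | 3,6-dibromo-2-lithiophenyl N,N-diethylcarbamate | CCN(CC)C(=O)Oc1c([Li])c(Br)ccc1Br | intermediate
4 | 3,6-dibromo-2-iodophenyl N,N-diethylcarbamate | CCN(CC)C(=O)Oc1c(I)c(Br)ccc1Br | intermediate
5 | 3,6-dibromo-2-iodophenol | Oc1c(I)c(Br)ccc1Br | intermediate
6 | 4-chlorobenzenesulfonyl chloride | O=S(=O)(Cl)c1ccc(Cl)cc1 | starting material
7 | 3,6-dibromo-2-iodophenyl 4-chlorobenzenesulfonate | O=S(=O)(Oc1c(I)c(Br)ccc1Br)c1ccc(Cl)cc1 | intermediate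
8 | 2,4-dibromophenol | Oc1ccc(Br)cc1Br | starting material
9 | trimethyl borate | COB(OC)OC | starting material
10 | chloromagnesium 2,4-dibromophenoxide | Cl[Mg]Oc1ccc(Br)cc1Br | intermediate
11 | 3,6-dibromo-2-(chloromagnesio)phenyl 4-chlorobenzenesulfonate | O=S(=O)(Oc1c([Mg]Cl)c(Br)ccc1Br)c1ccc(Cl)cc1 | intermediate
12 | 3,6-dibromobenzyne (1,4-dibromo-2,3-didehydrobenzene) | BrC1=CC=C(Br)C#C1 | intermediate
13 | [3,6-dibromo-2-(2,4-dibromophenoxy)phenyl]magnesium chloride | Cl[Mg]c1c(Br)ccc(Br)c1Oc1ccc(Br)cc1Br | intermediate
14 | dimethyl [3,6-dibromo-2-(2,4-dibromophenoxy)phenyl]boronate | COB(OC)c1c(Br)ccc(Br)c1Oc1ccc(Br)cc1Br | intermediate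
15 | [3,6-dibromo-2-(2,4-dibromophenoxy)phenyl]boronic acid | OB(O)c1c(Br)ccc(Br)c1Oc1ccc(Br)cc1Br | intermediate
16 | 3,6-dibromo-2-(2,4-dibromophenoxy)phenol | Oc1c(Br)ccc(Br)c1Oc1ccc(Br)cc1Br | target

**Totals and risks**

Total step count: 6. Longest linear sequence: 6 steps (1 → 2 → 4 → 5 → 7 → 15 → 16).

Steps most likely to fail:

Step 5. The aryne may be taken up by the arylmagnesium species present instead of by the weakly nucleophilic magnesium phenoxide. The phenoxide may also arylate at carbon instead of oxygen, or the adduct may lose MgBrCl before it is borylated. The fallback uses known chemistry without an aryne; it sets out from 8 and comes back to the route at 16. Commercial 1,4-dibromo-2-fluorobenzene (Fc1cc(Br)ccc1Br) is lithiated between fluorine and bromine with LiN(iPr)2 in THF at −78 °C and formylated with DMF to give 3,6-dibromo-2-fluorobenzaldehyde F1. Phenol 8 then displaces the fluoride ortho to the aldehyde (K2CO3, DMF, 90 °C, nucleophilic aromatic substitution) to give 3,6-dibromo-2-(2,4-dibromophenoxy)benzaldehyde F2. Baeyer–Villiger oxidation with mCPBA in CH2Cl2 (aryl migration, Dakin-type) should give 3,6-dibromo-2-(2,4-dibromophenoxy)phenyl formate F3. Mild hydrolysis (KOH, MeOH/H2O, rt; then aq HCl) gives 16.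

Step 2. The free aryllithium 3 may decay before iodine is added, by elimination of LiBr to an aryne, by migration of the carbamoyl group to carbon, or by bromine scrambling. The fallback keeps the aryllithium from accumulating and brings iodine in by ipso-substitution; it sets out from 2 and comes back at 4. LiN(iPr)2 is added at −78 °C to a THF solution of 2 and Me3SiCl (in situ quench) to give 3,6-dibromo-2-(trimethylsilyl)phenyl N,N-diethylcarbamate F4. Iododesilylation with ICl in CH2Cl2 (0 °C → rt) then gives 4.

Step 3. Hydroxide attack on a carbamate shielded by two ortho halogens may be slow, and forcing alkali may cost iodine or degrade the material. The fallback replaces the carbamate by an acid-labile acetal directing group; it sets out from 1 and comes back at 5. MOMCl and iPr2NEt in CH2Cl2 give 1,4-dibromo-2-(methoxymethoxy)benzene F5. LiN(iPr)2 in THF at −78 °C followed by I2 gives 1,4-dibromo-2-iodo-3-(methoxymethoxy)benzene F6. HCl in MeOH at 40 °C then releases 5.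

**Further compounds**

F1 | step 5 | 3,6-dibromo-2-fluorobenzaldehyde | O=Cc1c(F)c(Br)ccc1Br
F2 | step 5 | 3,6-dibromo-2-(2,4-dibromophenoxy)benzaldehyde | O=Cc1c(Br)ccc(Br)c1Oc1ccc(Br)cc1Br
F3 | step 5 | 3,6-dibromo-2-(2,4-dibromophenoxy)phenyl formate | O=COc1c(Br)ccc(Br)c1Oc1ccc(Br)cc1Br
F4 | step 2 | 3,6-dibromo-2-(trimethylsilyl)phenyl N,N-diethylcarbamate | CCN(CC)C(=O)Oc1c([Si](C)(C)C)c(Br)ccc1Br
F5 | step 3 | 1,4-dibromo-2-(methoxymethoxy)benzene | COCOc1cc(Br)ccc1Br
F6 | step 3 | 1,4-dibromo-2-iodo-3-(methoxymethoxy)benzene | COCOc1c(I)c(Br)ccc1Br
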